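**Retrosynthetic overview**
- The target comes from a MOM/TBS-protected chalcone by acid deprotection; the chalcone C(aryl)–C(=O) bond comes from a ring A aryllithium (via the bromide) and a cinnamoyl Weinreb amide.
- Key disconnection: the diarylmethine C–C(alkenyl) bond, made by rhodium/chiral-diene-catalysed enantioselective alkenylation of an ortho-quinone methide with an (E)-alkenyl boronate.
- The ortho-quinone methide precursor is a Petasis aminophenol from a ring A salicylaldehyde, morpholine and an arylboronic acid; ring A is built from resorcinol by iridium-catalysed C–H borylation/oxidation, O-methylation and ortho-lithiation/formylation.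
- The alkenyl boronate comes from alkyne hydroboration, after asymmetric propargylboration of a 3-arylpropanal made by Heck reaction of an aryl iodide with allyl alcohol.
- No ring is formed in the route: ring A is bought as resorcinol and the three para-oxygenated rings as 4-iodophenol.

Assumption: the diene enantiomer in step 13 is chosen to deliver 23; the sense of induction of the diene–rhodium catalyst is to be established by a model experiment.

**Step 1**
Reactants: 1 resorcinol
Product: 2 1,3-bis(methoxymethoxy)benzene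
Conditions: NaH (2.3 equiv), MOMCl (2.3 equiv), DMF, 0 °C to rt
Reagents that add atoms: chloromethyl methyl ether (MOMCl), COCCl
Why: Williamson-type O-alkylation of the bis-phenoxide installs two acetal ethers that later act as ortho-directing groups and are removable with acid.

**Step 2**
Reactants: 2 1,3-bis(methoxymethoxy)benzene
Product: 4 3,5-bis(methoxymethoxy)phenol, via aryl pinacol boronate 3 (not isolated)
Conditions: [Ir(OMe)(cod)]2 (1 mol %), 4,4'-di-tert-butyl-2,2'-bipyridine (2 mol %), B2pin2 (1.0 equiv), THF, 80 °C; then 30% H2O2, aq NaOH, 0 °C to rt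
Reagents that add atoms: hydrogen peroxide, OO
Why: Iridium-catalysed aromatic C–H borylation is sterically controlled and so goes to C5, the only position not flanked by a substituent, and oxidation of the C–B bond then gives the phenol (borylation/oxidation sequence).

**Step 3**
Reactants: 4 3,5-bis(methoxymethoxy)phenol
Product: 5 1-methoxy-3,5-bis(methoxymethoxy)benzene
Conditions: MeI, K2CO3, acetone, reflux
Reagents that add atoms: iodomethane, CI
Why: Williamson ether synthesis on the only free phenol fixes the methyl ether of ring A.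

**Step 4**
Reactants: 5 1-methoxy-3,5-bis(methoxymethoxy)benzene
Product: 7 4-methoxy-2,6-bis(methoxymethoxy)benzaldehyde, via aryllithium 6 (not isolated)
Conditions: n-BuLi (1.2 equiv), TMEDA, THF, 0 °C; DMF, −78 °C to rt; then H2O
Reagents that add atoms: N,N-dimethylformamide, CN(C)C=O
Why: Directed ortho-metalation places lithium on the carbon between the two OMOM groups (which cooperate and outrank OMe as directors), and formylation with DMF gives the symmetrical aldehyde with unambiguous regiochemistry.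

**Step 5**
Reactants: 7 4-methoxy-2,6-bis(methoxymethoxy)benzaldehyde
Product: 8 2-hydroxy-4-methoxy-6-(methoxymethoxy)benzaldehyde
Conditions: MgBr2·OEt2 (1.3 equiv), Et2O/toluene, 0 °C to rt; then H2O
Reagents that add atoms: none
Why: Chelation-controlled acetal cleavage removes one ortho MOM group through magnesium bound between the aldehyde oxygen and that acetal, and the resulting phenoxide–aldehyde chelate (later the hydrogen-bonded phenol) protects the second, equivalent MOM ether.

**Step 6**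
Reactants: 9 4-iodophenol
Product: 10 1-iodo-4-(methoxymethoxy)benzene
Conditions: NaH, MOMCl, THF/DMF, 0 °C to rt
Reagents that add atoms: chloromethyl methyl ether (MOMCl), COCCl
Why: Williamson-type protection of the phenol gives the common aryl iodide used for three of the four arene-bearing fragments.

**Step 7**
Reactants: 10 1-iodo-4-(methoxymethoxy)benzene
Product: 12 [4-(methoxymethoxy)phenyl]boronic acid, via arylmagnesium chloride 11 (not isolated)
Conditions: i-PrMgCl·LiCl (1.1 equiv), THF, 0 °C; B(OMe)3 (2 equiv), −78 °C to rt; then H2O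
Reagents that add atoms: trimethyl borate, COB(OC)OC; water, O
Why: Iodine–magnesium exchange followed by borylation with a trialkyl borate and neutral hydrolysis gives the boronic acid without touching the MOM ether.

**Step 8**
Reactants: 8 2-hydroxy-4-methoxy-6-(methoxymethoxy)benzaldehyde; 12 [4-(methoxymethoxy)phenyl]boronic acid
Product: 13 5-methoxy-3-(methoxymethoxy)-2-{[4-(methoxymethoxy)phenyl](morpholin-4-yl)methyl}phenol (racemic)
Conditions: morpholine (1.1 equiv), EtOH, 60 °C
Reagents that add atoms: morpholine, C1COCCN1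
Why: In this Petasis borono-Mannich reaction the iminium ion from the salicylaldehyde and morpholine is arylated from the boronate bound to the free ortho phenoxide, and the new stereocentre is irrelevant because step 13 erases it.

**Step 9**
Reactants: 10 1-iodo-4-(methoxymethoxy)benzene; 14 prop-2-en-1-ol
Product: 15 3-[4-(methoxymethoxy)phenyl]propanal
Conditions: Pd(OAc)2 (2 mol %), n-Bu4NCl, NaHCO3, DMF, 45 °C
Reagents that add atoms: none
Why: Heck reaction under phase-transfer (Jeffery) conditions adds aryl–palladium to the terminal alkene carbon, and β-hydride elimination toward the carbinol carbon followed by tautomerisation gives the 3-arylpropanal directly.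

**Step 10**
Reactants: 16 3-bromoprop-1-yne; 15 3-[4-(methoxymethoxy)phenyl]propanal
Product: 19 (3R)-1-[4-(methoxymethoxy)phenyl]hex-5-yn-3-ol, via allenylmagnesium bromide 17 (not isolated), via B-allenyldiisopinocampheylborane 18 (not isolated)
Conditions: Mg, HgCl2 (cat.), Et2O, 0 °C; (−)-Ipc2BOMe [from (+)-α-pinene], −78 °C to rt; 15, −78 °C; then NaOH, H2O2
Reagents that add atoms: none
Why: Brown-type asymmetric propargylboration proceeds through a closed six-membered SE2' transition state in which the isopinocampheyl groups from (+)-α-pinene expose the same aldehyde face as in the analogous allylboration, which sets the (R)-carbinol and gives no allenyl isomer.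

**Step 11**
Reactants: 19 (3R)-1-[4-(methoxymethoxy)phenyl]hex-5-yn-3-ol
Product: 20 tert-butyl({(3R)-1-[4-(methoxymethoxy)phenyl]hex-5-yn-3-yl}oxy)dimethylsilane
Conditions: TBSCl, imidazole, DMF, rt
Reagents that add atoms: tert-butyldimethylsilyl chloride, CC(C)(C)[Si](C)(C)Cl
Why: Silylation of the secondary alcohol gives an ether that survives hydroboration, aqueous base and organolithium reagents and falls off in the final acid step.

**Step 12**
Reactants: 20 tert-butyl({(3R)-1-[4-(methoxymethoxy)phenyl]hex-5-yn-3-yl}oxy)dimethylsilane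
Product: 21 tert-butyl({(3R,5E)-1-[4-(methoxymethoxy)phenyl]-6-(4,4,5,5-tetramethyl-1,3,2-dioxaborolan-2-yl)hex-5-en-3-yl}oxy)dimethylsilane
Conditions: HBpin (1.3 equiv), Cp2Zr(H)Cl (10 mol %), Et3N (10 mol %), neat, 60 °C
Reagents that add atoms: pinacolborane, [H]B1OC(C)(C)C(C)(C)O1
Why: Zirconium-catalysed syn, anti-Markovnikov hydroboration of the terminal alkyne gives only the (E)-alkenyl boronate and leaves the silyl and MOM ethers alone.

**Step 13**
Reactants: 13 5-methoxy-3-(methoxymethoxy)-2-{[4-(methoxymethoxy)phenyl](morpholin-4-yl)methyl}phenol (racemic); 21 tert-butyl({(3R,5E)-1-[4-(methoxymethoxy)phenyl]-6-(4,4,5,5-tetramethyl-1,3,2-dioxaborolan-2-yl)hex-5-en-3-yl}oxy)dimethylsilane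
Product: 23 2-[(1S,2E,5R)-5-{[tert-butyl(dimethyl)silyl]oxy}-1,7-bis[4-(methoxymethoxy)phenyl]hept-2-en-1-yl]-5-methoxy-3-(methoxymethoxy)phenol, via ortho-quinone methide 22 (not isolated)
Conditions: [RhCl(C2H4)2]2 (2.5 mol %), 2,5-diphenylbicyclo[2.2.2]octa-2,5-diene (5.5 mol %) of the appropriate hand, K3PO4 (3 equiv), 21 (1.5 equiv), 1,4-dioxane/H2O 10:1, 60 °C
Reagents that add atoms: none
Why: Proposed new method: rhodium/chiral-diene-catalysed enantioselective 1,4-alkenylation of a transient ortho-quinone methide, in which base expels morpholine from 13 to give the electron-rich ortho-quinone methide 22, the hydroxorhodium–diene complex transmetalates the (E)-alkenyl boronate 21 with retention of alkene geometry, the alkenylrhodium species inserts the exocyclic C=C of 22 on the enantiotopic face left open by the C2-symmetric diene (setting the (S)-diarylmethine centre, with the remote (R)-silyloxy centre as a spectator) and aromatisation-driven protonolysis of the rhodium aryloxide releases 23; the closest known reaction types are rhodium/chiral-diene-catalysed conjugate arylation of in situ generated ortho-quinone methides with arylboron reagents and rhodium-catalysed 1,4-addition of alkenylboronates to enones.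

**Step 14**
Reactants: 23 2-[(1S,2E,5R)-5-{[tert-butyl(dimethyl)silyl]oxy}-1,7-bis[4-(methoxymethoxy)phenyl]hept-2-en-1-yl]-5-methoxy-3-(methoxymethoxy)phenol
Product: 24 tert-butyl({(3R,5E,7S)-7-[4-methoxy-2,6-bis(methoxymethoxy)phenyl]-1,7-bis[4-(methoxymethoxy)phenyl]hept-5-en-3-yl}oxy)dimethylsilane
Conditions: NaH, MOMCl, THF/DMF, 0 °C
Reagents that add atoms: chloromethyl methyl ether (MOMCl), COCCl
Why: Williamson-type re-protection of the phenol masks the acidic OH before lithiation and makes the two remaining C–H positions of ring A equivalent, while the non-enolisable stereocentres are unaffected.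

**Step 15**
Reactants: 24 tert-butyl({(3R,5E,7S)-7-[4-methoxy-2,6-bis(methoxymethoxy)phenyl]-1,7-bis[4-(methoxymethoxy)phenyl]hept-5-en-3-yl}oxy)dimethylsilane
Product: 25 tert-butyl({(3R,5E,7S)-7-[3-bromo-4-methoxy-2,6-bis(methoxymethoxy)phenyl]-1,7-bis[4-(methoxymethoxy)phenyl]hept-5-en-3-yl}oxy)dimethylsilane
Conditions: NBS (1.0 equiv), MeCN, −30 to 0 °C, dark
Reagents that add atoms: N-bromosuccinimide, BrN1C(=O)CCC1=O
Why: Electrophilic aromatic bromination goes to the 1,3,5-trioxygenated ring A, which is far more nucleophilic than the para-alkoxyphenyl rings or the 1,2-disubstituted alkene, and its two free positions are equivalent so one monobromide forms.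

**Step 16**
Reactants: 10 1-iodo-4-(methoxymethoxy)benzene; 26 N-methoxy-N-methylprop-2-enamide
Product: 27 (2E)-N-methoxy-3-[4-(methoxymethoxy)phenyl]-N-methylprop-2-enamide
Conditions: Pd(OAc)2 (2 mol %), P(o-tol)3 (4 mol %), Et3N, MeCN, 80 °C
Reagents that add atoms: none
Why: Mizoroki–Heck arylation of the acrylamide gives the (E)-cinnamoyl Weinreb amide by syn insertion and syn β-hydride elimination.

**Step 17**
Reactants: 25 tert-butyl({(3R,5E,7S)-7-[3-bromo-4-methoxy-2,6-bis(methoxymethoxy)phenyl]-1,7-bis[4-(methoxymethoxy)phenyl]hept-5-en-3-yl}oxy)dimethylsilane; 27 (2E)-N-methoxy-3-[4-(methoxymethoxy)phenyl]-N-methylprop-2-enamide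
Product: 29 (2E)-1-{3-[(1S,2E,5R)-5-{[tert-butyl(dimethyl)silyl]oxy}-1,7-bis[4-(methoxymethoxy)phenyl]hept-2-en-1-yl]-6-methoxy-2,4-bis(methoxymethoxy)phenyl}-3-[4-(methoxymethoxy)phenyl]prop-2-en-1-one, via aryllithium 28 (not isolated)
Conditions: t-BuLi (2.1 equiv), THF, −78 °C, 20 min; 27 (1.4 equiv), −78 to −30 °C; then H2O
Reagents that add atoms: none
Why: Bromine–lithium exchange at −78 °C outruns deprotonation of the doubly benzylic allylic C–H so the stereocentre is untouched, and 1,2-addition of the aryllithium to the Weinreb amide gives a chelated tetrahedral intermediate that collapses to the (E)-enone only on work-up (Weinreb ketone synthesis).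

**Step 18**
Reactants: 29 (2E)-1-{3-[(1S,2E,5R)-5-{[tert-butyl(dimethyl)silyl]oxy}-1,7-bis[4-(methoxymethoxy)phenyl]hept-2-en-1-yl]-6-methoxy-2,4-bis(methoxymethoxy)phenyl}-3-[4-(methoxymethoxy)phenyl]prop-2-en-1-one
Product: 30 (2E)-1-{2,4-dihydroxy-3-[(1S,2E,5R)-5-hydroxy-1,7-bis(4-hydroxyphenyl)hept-2-en-1-yl]-6-methoxyphenyl}-3-(4-hydroxyphenyl)prop-2-en-1-one
Conditions: 3 M aq HCl, MeOH/THF, 35 °C
Reagents that add atoms: none
Why: Acid-catalysed acetal exchange and silyl ether solvolysis remove the five MOM groups and the TBS group in one operation under conditions mild enough to leave the 2'-hydroxychalcone uncyclised and both non-enolisable stereocentres intact.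

**Compound list**
1 | resorcinol | Oc1cccc(O)c1 | starting material
2 | 1,3-bis(methoxymethoxy)benzene | COCOc1cccc(OCOC)c1 | intermediate
3 | 2-[3,5-bis(methoxymethoxy)phenyl]-4,4,5,5-tetramethyl-1,3,2-dioxaborolane | COCOc1cc(OCOC)cc(c1)B1OC(C)(C)C(C)(C)O1 | intermediate (not isolated)
4 | 3,5-bis(methoxymethoxy)phenol | COCOc1cc(O)cc(OCOC)c1 | intermediate
5 | 1-methoxy-3,5-bis(methoxymethoxy)benzene | COCOc1cc(OC)cc(OCOC)c1 | intermediate
6 | [4-methoxy-2,6-bis(methoxymethoxy)phenyl]lithium | [Li]c1c(OCOC)cc(OC)cc1OCOC | intermediate (not isolated)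
7 | 4-methoxy-2,6-bis(methoxymethoxy)benzaldehyde | COCOc1cc(OC)cc(OCOC)c1C=O | intermediate
8 | 2-hydroxy-4-methoxy-6-(methoxymethoxy)benzaldehyde | COCOc1cc(OC)cc(O)c1C=O | intermediate
9 | 4-iodophenol | Oc1ccc(I)cc1 | starting material
10 | 1-iodo-4-(methoxymethoxy)benzene | COCOc1ccc(I)cc1 | intermediate
11 | [4-(methoxymethoxy)phenyl]magnesium chloride | COCOc1ccc([Mg]Cl)cc1 | intermediate (not isolated)
12 | [4-(methoxymethoxy)phenyl]boronic acid | COCOc1ccc(B(O)O)cc1 | intermediate
13 | 5-methoxy-3-(methoxymethoxy)-2-{[4-(methoxymethoxy)phenyl](morpholin-4-yl)methyl}phenol (racemic) | COCOc1cc(OC)cc(O)c1C(N1CCOCC1)c1ccc(OCOC)cc1 | intermediate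
14 | prop-2-en-1-ol (allyl alcohol) | C=CCO | starting material
15 | 3-[4-(methoxymethoxy)phenyl]propanal | O=CCCc1ccc(OCOC)cc1 | intermediate
16 | 3-bromoprop-1-yne (propargyl bromide) | C#CCBr | starting material
17 | propa-1,2-dien-1-ylmagnesium bromide | C=C=C[Mg]Br | intermediate (not isolated)
18 | B-allenyldiisopinocampheylborane, both isopinocampheyl groups (1R,2S,3R,5R), from (+)-α-pinene | C=C=CB([C@@H]1C[C@@H]2C[C@H]([C@H]1C)C2(C)C)[C@@H]1C[C@@H]2C[C@H]([C@H]1C)C2(C)C | intermediate (not isolated)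
19 | (3R)-1-[4-(methoxymethoxy)phenyl]hex-5-yn-3-ol | C#CC[C@H](O)CCc1ccc(OCOC)cc1 | intermediate
20 | tert-butyl({(3R)-1-[4-(methoxymethoxy)phenyl]hex-5-yn-3-yl}oxy)dimethylsilane | C#CC[C@H](O[Si](C)(C)C(C)(C)C)CCc1ccc(OCOC)cc1 | intermediate
21 | tert-butyl({(3R,5E)-1-[4-(methoxymethoxy)phenyl]-6-(4,4,5,5-tetramethyl-1,3,2-dioxaborolan-2-yl)hex-5-en-3-yl}oxy)dimethylsilane | CC1(C)OB(/C=C/C[C@H](O[Si](C)(C)C(C)(C)C)CCc2ccc(OCOC)cc2)OC1(C)C | intermediate
22 | 3-methoxy-5-(methoxymethoxy)-6-{[4-(methoxymethoxy)phenyl]methylidene}cyclohexa-2,4-dien-1-one | COCOC1=CC(OC)=CC(=O)C1=Cc1ccc(OCOC)cc1 | intermediate (not isolated)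
23 | 2-[(1S,2E,5R)-5-{[tert-butyl(dimethyl)silyl]oxy}-1,7-bis[4-(methoxymethoxy)phenyl]hept-2-en-1-yl]-5-methoxy-3-(methoxymethoxy)phenol | COCOc1cc(OC)cc(O)c1[C@@H](/C=C/C[C@H](O[Si](C)(C)C(C)(C)C)CCc1ccc(OCOC)cc1)c1ccc(OCOC)cc1 | intermediate
24 | tert-butyl({(3R,5E,7S)-7-[4-methoxy-2,6-bis(methoxymethoxy)phenyl]-1,7-bis[4-(methoxymethoxy)phenyl]hept-5-en-3-yl}oxy)dimethylsilane | COCOc1cc(OC)cc(OCOC)c1[C@@H](/C=C/C[C@H](O[Si](C)(C)C(C)(C)C)CCc1ccc(OCOC)cc1)c1ccc(OCOC)cc1 | intermediate
25 | tert-butyl({(3R,5E,7S)-7-[3-bromo-4-methoxy-2,6-bis(methoxymethoxy)phenyl]-1,7-bis[4-(methoxymethoxy)phenyl]hept-5-en-3-yl}oxy)dimethylsilane | COCOc1cc(OC)c(Br)c(OCOC)c1[C@@H](/C=C/C[C@H](O[Si](C)(C)C(C)(C)C)CCc1ccc(OCOC)cc1)c1ccc(OCOC)cc1 | intermediate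
26 | N-methoxy-N-methylprop-2-enamide | CON(C)C(=O)C=C | starting material
27 | (2E)-N-methoxy-3-[4-(methoxymethoxy)phenyl]-N-methylprop-2-enamide | CON(C)C(=O)/C=C/c1ccc(OCOC)cc1 | intermediate
28 | {3-[(1S,2E,5R)-5-{[tert-butyl(dimethyl)silyl]oxy}-1,7-bis[4-(methoxymethoxy)phenyl]hept-2-en-1-yl]-6-methoxy-2,4-bis(methoxymethoxy)phenyl}lithium | COCOc1cc(OC)c([Li])c(OCOC)c1[C@@H](/C=C/C[C@H](O[Si](C)(C)C(C)(C)C)CCc1ccc(OCOC)cc1)c1ccc(OCOC)cc1 | intermediate (not isolated)
29 | (2E)-1-{3-[(1S,2E,5R)-5-{[tert-butyl(dimethyl)silyl]oxy}-1,7-bis[4-(methoxymethoxy)phenyl]hept-2-en-1-yl]-6-methoxy-2,4-bis(methoxymethoxy)phenyl}-3-[4-(methoxymethoxy)phenyl]prop-2-en-1-one | COCOc1cc(OC)c(C(=O)/C=C/c2ccc(OCOC)cc2)c(OCOC)c1[C@@H](/C=C/C[C@H](O[Si](C)(C)C(C)(C)C)CCc1ccc(OCOC)cc1)c1ccc(OCOC)cc1 | intermediate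
30 | (2E)-1-{2,4-dihydroxy-3-[(1S,2E,5R)-5-hydroxy-1,7-bis(4-hydroxyphenyl)hept-2-en-1-yl]-6-methoxyphenyl}-3-(4-hydroxyphenyl)prop-2-en-1-one | COc1cc(O)c([C@@H](/C=C/C[C@H](O)CCc2ccc(O)cc2)c2ccc(O)cc2)c(O)c1C(=O)/C=C/c1ccc(O)cc1 | target

**Step count**
Total step count: 18.
Longest linear sequence: 11 steps (steps 1, 2, 3, 4, 5, 8, 13, 14, 15, 17, 18).

**Steps most likely to fail and their fallbacks**

Step 13 (the proposed new rhodium-catalysed alkenylation) may fail through slow insertion into the electron-rich quinone methide, protodeboronation or poor face selectivity. The fallback uses only known chemistry and a different disconnection, making the aryl–methine bond by copper catalysis and the alkene by metathesis. It sets out from aldehyde 7, boronic acid 12 and alkyne 20 and rejoins the route at 24, bypassing steps 13 and 14.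
- Aldehyde 7 undergoes Horner–Wadsworth–Emmons olefination (triethyl phosphonoacetate, NaH, THF) to ethyl (2E)-3-[4-methoxy-2,6-bis(methoxymethoxy)phenyl]prop-2-enoate F1.
- DIBAL-H reduction gives (2E)-3-[4-methoxy-2,6-bis(methoxymethoxy)phenyl]prop-2-en-1-ol F2.
- Phosphorylation (ClP(O)(OEt)2, pyridine) gives diethyl (2E)-3-[4-methoxy-2,6-bis(methoxymethoxy)phenyl]prop-2-en-1-yl phosphate F3.
- Boronic acid 12 is condensed with neopentyl glycol to 2-[4-(methoxymethoxy)phenyl]-5,5-dimethyl-1,3,2-dioxaborinane F4.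
- Copper-catalysed enantioselective SN2' allylic arylation of F3 with F4 (CuCl, chiral imidazolinium carbene precursor, NaOMe, THF, 30 °C) gives 5-methoxy-1,3-bis(methoxymethoxy)-2-{(1S)-1-[4-(methoxymethoxy)phenyl]prop-2-en-1-yl}benzene F5.
- Alkyne 20 is semi-hydrogenated (H2, Pd/CaCO3 poisoned with Pb(OAc)2, quinoline) to tert-butyl({(3R)-1-[4-(methoxymethoxy)phenyl]hex-5-en-3-yl}oxy)dimethylsilane F6.
- (E)-Selective cross-metathesis of F5 with excess F6 (second-generation Hoveyda–Grubbs catalyst, CH2Cl2, 40 °C) gives 24.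

Step 17 may fail because the hindered aryllithium, flanked by OMe and OMOM, adds sluggishly to the Weinreb amide or is quenched by proton transfer. The fallback avoids organolithium chemistry and builds the enone by aldol condensation. It sets out from bromide 25 and iodide 10 and rejoins at 29.
- Stille coupling of 25 with tributyl(1-ethoxyvinyl)stannane (Pd(PPh3)4, toluene, 100 °C) gives tert-butyl({(3R,5E,7S)-7-[3-(1-ethoxyethenyl)-4-methoxy-2,6-bis(methoxymethoxy)phenyl]-1,7-bis[4-(methoxymethoxy)phenyl]hept-5-en-3-yl}oxy)dimethylsilane F7.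
- Brief hydrolysis (1 M HCl, THF, 0 °C) gives 1-{3-[(1S,2E,5R)-5-{[tert-butyl(dimethyl)silyl]oxy}-1,7-bis[4-(methoxymethoxy)phenyl]hept-2-en-1-yl]-6-methoxy-2,4-bis(methoxymethoxy)phenyl}ethan-1-one F8.
- Iodide 10 is converted (i-PrMgCl·LiCl, then DMF) into 4-(methoxymethoxy)benzaldehyde F9.
- Claisen–Schmidt condensation of F8 with F9 (KOH, EtOH/THF, rt) gives 29.

Step 18 may fail because protic acid can ionise the doubly benzylic allylic C–aryl bond (epimerisation or retro-Friedel–Crafts cleavage) or cyclise the 2'-hydroxychalcone to a flavanone. The fallback replaces the one-pot protic deprotection by a two-stage unmasking without Brønsted acid. It sets out from 29 and rejoins at 30.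
- The five aryl MOM ethers are converted by TMSOTf and 2,2'-bipyridyl (CH2Cl2, 0 °C, then water) into (2E)-1-{3-[(1S,2E,5R)-5-{[tert-butyl(dimethyl)silyl]oxy}-1,7-bis(4-hydroxyphenyl)hept-2-en-1-yl]-2,4-dihydroxy-6-methoxyphenyl}-3-(4-hydroxyphenyl)prop-2-en-1-one F10.
- The silyl ether is then removed with pyridine-buffered HF·pyridine (THF, 0 °C) to give 30.

**Further compounds**
F1 | step 13 | ethyl (2E)-3-[4-methoxy-2,6-bis(methoxymethoxy)phenyl]prop-2-enoate | CCOC(=O)/C=C/c1c(OCOC)cc(OC)cc1OCOC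
F2 | step 13 | (2E)-3-[4-methoxy-2,6-bis(methoxymethoxy)phenyl]prop-2-en-1-ol | OC/C=C/c1c(OCOC)cc(OC)cc1OCOC
F3 | step 13 | diethyl (2E)-3-[4-methoxy-2,6-bis(methoxymethoxy)phenyl]prop-2-en-1-yl phosphate | CCOP(=O)(OCC)OC/C=C/c1c(OCOC)cc(OC)cc1OCOC
F4 | step 13 | 2-[4-(methoxymethoxy)phenyl]-5,5-dimethyl-1,3,2-dioxaborinane | COCOc1ccc(cc1)B1OCC(C)(C)CO1
F5 | step 13 | 5-methoxy-1,3-bis(methoxymethoxy)-2-{(1S)-1-[4-(methoxymethoxy)phenyl]prop-2-en-1-yl}benzene | COCOc1cc(OC)cc(OCOC)c1[C@@H](C=C)c1ccc(OCOC)cc1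
F6 | step 13 | tert-butyl({(3R)-1-[4-(methoxymethoxy)phenyl]hex-5-en-3-yl}oxy)dimethylsilane | C=CC[C@H](O[Si](C)(C)C(C)(C)C)CCc1ccc(OCOC)cc1
F7 | step 17 | tert-butyl({(3R,5E,7S)-7-[3-(1-ethoxyethenyl)-4-methoxy-2,6-bis(methoxymethoxy)phenyl]-1,7-bis[4-(methoxymethoxy)phenyl]hept-5-en-3-yl}oxy)dimethylsilane | CCOC(=C)c1c(OC)cc(OCOC)c([C@@H](/C=C/C[C@H](O[Si](C)(C)C(C)(C)C)CCc2ccc(OCOC)cc2)c2ccc(OCOC)cc2)c1OCOC
F8 | step 17 | 1-{3-[(1S,2E,5R)-5-{[tert-butyl(dimethyl)silyl]oxy}-1,7-bis[4-(methoxymethoxy)phenyl]hept-2-en-1-yl]-6-methoxy-2,4-bis(methoxymethoxy)phenyl}ethan-1-one | CC(=O)c1c(OC)cc(OCOC)c([C@@H](/C=C/C[C@H](O[Si](C)(C)C(C)(C)C)CCc2ccc(OCOC)cc2)c2ccc(OCOC)cc2)c1OCOC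
F9 | step 17 | 4-(methoxymethoxy)benzaldehyde | COCOc1ccc(C=O)cc1
F10 | step 18 | (2E)-1-{3-[(1S,2E,5R)-5-{[tert-butyl(dimethyl)silyl]oxy}-1,7-bis(4-hydroxyphenyl)hept-2-en-1-yl]-2,4-dihydroxy-6-methoxyphenyl}-3-(4-hydroxyphenyl)prop-2-en-1-one | COc1cc(O)c([C@@H](/C=C/C[C@H](O[Si](C)(C)C(C)(C)C)CCc2ccc(O)cc2)c2ccc(O)cc2)c(O)c1C(=O)/C=C/c1ccc(O)cc1
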